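## Retrosynthetic overview

- Rings A and B and all four stereocentres (C4, C5, C9, C10) are carried over unchanged from levopimaric acid 1. No ring is formed in the route; ring C is removed.
- The C8=C14 and C12=C13 bonds of 1 are cleaved oxidatively to keto diacid 2 (C8 ketone, C12 acid). C17 is put back by Wittig methylenation to give ene diacid 3.
- Key disconnection C11–C12 (together with C15–O): the C12 carboxyl of 3, activated as N-hydroxyphthalimide ester 4, is the carbon that leaves. The C12–C16 chain is isoprene 5 plus acetate, joined under blue light with palladium to give target 6.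

Assumption: levopimaric acid 1 (main resin acid of pine oleoresin) is taken as a purchasable bulk chiral starting material; the target is read from the SMILES as 15-acetoxylabda-8(17),13E-dien-18-oic acid, (4R,5R,9S,10R).

## Route

Step 1
Reactants: 1 levopimaric acid [abieta-8(14),12-dien-18-oic acid]
Product: 2 8-oxo-13,14,15,16,17-pentanorlabdane-12,18-dioic acid
Conditions: RuCl3·H2O (4 mol %), NaIO4 (7 equiv), EtOAc–MeCN–H2O (2:2:3), 0 °C to rt
Reagents that add atoms: sodium periodate, [Na+].[O-]I(=O)(=O)=O (oxygen, passed on by RuO4); water, O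
Why: RuO4 made in situ cleaves both trisubstituted C=C bonds of the ring-C diene (Sharpless ruthenium-catalysed oxidative cleavage), leaving C8 as a ketone and C12 as CO2H while C13–C17 leave as one keto acid; no stereocentre is made, and C9, now α to the ketone, stays in its stable equatorial (9β side chain) configuration.

Step 2
Reactants: 2 8-oxo-13,14,15,16,17-pentanorlabdane-12,18-dioic acid
Product: 3 13,14,15,16-tetranorlabd-8(17)-ene-12,18-dioic acid
Conditions: Ph3PCH3Br (4 equiv), KOtBu (6 equiv), THF, 0 °C to 60 °C; AcOH quench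
Reagents that add atoms: methyltriphenylphosphonium bromide, C[P+](c1ccccc1)(c1ccccc1)c1ccccc1.[Br-]
Why: Wittig methylenation on the dipotassium dicarboxylate, in which the C8 ketone is the only electrophile; no new stereocentre, and any enolisation at C9 returns the thermodynamically favoured natural epimer.

Step 3
Reactants: 3 13,14,15,16-tetranorlabd-8(17)-ene-12,18-dioic acid
Product: 4 12-(1,3-dioxoisoindolin-2-yl) hydrogen 13,14,15,16-tetranorlabd-8(17)-ene-12,18-dioate
Conditions: N-hydroxyphthalimide (1.05 equiv), DIC (1.05 equiv), DMAP (5 mol %), CH2Cl2, 0 °C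
Reagents that add atoms: N-hydroxyphthalimide, O=C1c2ccccc2C(=O)N1O
Why: Steglich-type carbodiimide esterification should select the unhindered primary CH2CO2H over the neopentyl-like tertiary C18 acid, which reacts far more slowly at 0 °C with one equivalent of reagent; no stereocentre is touched.

Step 4
Reactants: 4 12-(1,3-dioxoisoindolin-2-yl) hydrogen 13,14,15,16-tetranorlabd-8(17)-ene-12,18-dioate; 5 isoprene
Product: 6 15-acetoxylabda-8(17),13E-dien-18-oic acid (target)
Conditions: Pd(PPh3)4 (5 mol %), Xantphos (6 mol %), 5 (20 equiv), Bu4NOAc (3 equiv), AcOH (10 equiv), DMA, 450 nm LEDs, 25 °C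
Reagents that add atoms: acetic acid, CC(=O)O, delivered as acetate from the buffer with tetrabutylammonium acetate, CCCC[N+](CCCC)(CCCC)CCCC.CC(=O)[O-]
Why: Proposed new method: a light-driven palladium radical–polar crossover three-component 1,4-carboacetoxylation of isoprene — photoexcited zerovalent palladium gives one electron to the N-hydroxyphthalimide ester, CO2 and phthalimide anion leave, the primary C11 radical adds to C1 of s-trans isoprene (20 equiv, so that addition outruns 3-exo attack on the C8 methylene), the resulting E-configured allyl radical is captured by monovalent palladium as an η3-allyl complex of divalent palladium, and acetate opens it at the unhindered CH2 terminus, while any tertiary acetate is re-ionised by zerovalent palladium and funnelled to the linear E primary acetate and the AcOH buffer keeps phthalimide protonated so that it does not compete as N-nucleophile; this makes C11–C12 and C15–O and sets the 13E geometry (no stereocentre is formed, C9 is untouched); closest known reaction type: visible-light palladium-catalysed 1,4-carboamination of butadiene with alkyl halides or redox-active esters through radical-derived π-allylpalladium intermediates.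

## Compound list

1 | levopimaric acid, abieta-8(14),12-dien-18-oic acid, (1R,4aR,4bS,10aR); 4α-CO2H, 4β-CH3, 5α-H, 9α-H, 10β-CH3 | C1=C2CC[C@@H]3[C@](C)(CCC[C@@]3(C)C(=O)O)[C@H]2CC=C1C(C)C | starting material
2 | 8-oxo-13,14,15,16,17-pentanorlabdane-12,18-dioic acid; trans-decalin with C8 ketone, 9β-CH2CO2H (9α-H), 4α-CO2H, 4β-CH3, 5α-H, 10β-CH3 | O=C1CC[C@@H]2[C@](C)(CCC[C@@]2(C)C(=O)O)[C@H]1CC(=O)O | intermediate
3 | 13,14,15,16-tetranorlabd-8(17)-ene-12,18-dioic acid; as 2 but with exocyclic C8=CH2 | C=C1CC[C@@H]2[C@](C)(CCC[C@@]2(C)C(=O)O)[C@H]1CC(=O)O | intermediate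
4 | 12-(1,3-dioxoisoindolin-2-yl) hydrogen 13,14,15,16-tetranorlabd-8(17)-ene-12,18-dioate; N-hydroxyphthalimide ester at C12, free C18 acid | C=C1CC[C@@H]2[C@](C)(CCC[C@@]2(C)C(=O)O)[C@H]1CC(=O)ON1C(=O)c2ccccc2C1=O | intermediate
5 | isoprene (2-methylbuta-1,3-diene) | C=CC(C)=C | starting material
6 | 15-acetoxylabda-8(17),13E-dien-18-oic acid; (1R,4aR,5S,8aR)-5-[(3E)-5-acetoxy-3-methylpent-3-enyl]-1,4a-dimethyl-6-methylidenedecahydronaphthalene-1-carboxylic acid | C=C1CC[C@@H]2[C@](C)(CCC[C@@]2(C)C(=O)O)[C@H]1CC/C(C)=C/COC(C)=O | target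

## Step count and risks

Total step count: 4. Longest linear sequence: 4 (1 → 2 → 3 → 4 → 6).

The three steps most likely to fail:

**Step 4 (the proposed new coupling).** Possible failures:
- radical attack at C4 instead of C1 of isoprene, which puts the methyl on C14 instead of C13;
- N-allylation of phthalimide;
- 1,2-vinyl shift of the homoallylic C11 radical;
- partial loss of E geometry.

The fallback uses known chemistry only, sets out from 4 and returns to the route at 6. NaBH4 in THF–H2O at 0 °C reduces the active ester to 12-hydroxy-13,14,15,16-tetranorlabd-8(17)-en-18-oic acid F1. I2, PPh3 and imidazole in CH2Cl2 give 12-iodo-13,14,15,16-tetranorlabd-8(17)-en-18-oic acid F2. LiC≡CH·ethylenediamine (3 equiv, DMSO, rt) displaces iodide to give 15,16-dinorlabd-8(17)-en-13-yn-18-oic acid F3. Negishi carboalumination (Me3Al, Cp2ZrCl2, CH2Cl2; then n-BuLi and paraformaldehyde) gives 15-hydroxylabda-8(17),13E-dien-18-oic acid F4, with the E geometry fixed by syn addition of methyl and aluminium. Ac2O and pyridine then acetylate the primary alcohol to 6.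

**Step 3 (choice between the two acids).** Tertiary acids of this type do form N-hydroxyphthalimide esters, so the selectivity is only kinetic and some C18 or double activation is possible. The fallback removes the choice by protection, sets out from 3 and returns at 6. SEMCl and iPr2NEt in CH2Cl2 esterify both acids to bis[2-(trimethylsilyl)ethoxymethyl] 13,14,15,16-tetranorlabd-8(17)-ene-12,18-dioate F5. LiOH (1.1 equiv, THF–H2O, 0 °C) saponifies only the unhindered C12 ester to 18-[2-(trimethylsilyl)ethoxymethyl] hydrogen 13,14,15,16-tetranorlabd-8(17)-ene-12,18-dioate F6. DIC and N-hydroxyphthalimide then give the 12-(1,3-dioxoisoindolin-2-yl) 18-[2-(trimethylsilyl)ethoxymethyl] diester F7 with no selectivity question. The coupling of step 4 gives 2-(trimethylsilyl)ethoxymethyl 15-acetoxylabda-8(17),13E-dien-18-oate F8. MgBr2·OEt2 in Et2O at rt frees the acid 6 without touching the allylic acetate.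

**Step 2 (Wittig on an enolisable, poorly soluble keto dicarboxylate).** Conversion may be low. The fallback is a Peterson route, sets out from 2 and returns at 3. Me3SiCH2Li (4 equiv) with CeCl3 in THF at −78 °C adds to the ketone from the α face to give 8β-hydroxy-17-trimethylsilyl-13,14,15,16-tetranorlabdane-12,18-dioic acid F9, kept as its salt. KOtBu in THF at 0 °C to rt then brings about Peterson elimination to the exocyclic alkene 3. Either C8 epimer of the adduct gives the same alkene.

## Further compounds

F1 | step 4 | 12-hydroxy-13,14,15,16-tetranorlabd-8(17)-en-18-oic acid | C=C1CC[C@@H]2[C@](C)(CCC[C@@]2(C)C(=O)O)[C@H]1CCO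
F2 | step 4 | 12-iodo-13,14,15,16-tetranorlabd-8(17)-en-18-oic acid | C=C1CC[C@@H]2[C@](C)(CCC[C@@]2(C)C(=O)O)[C@H]1CCI
F3 | step 4 | 15,16-dinorlabd-8(17)-en-13-yn-18-oic acid | C=C1CC[C@@H]2[C@](C)(CCC[C@@]2(C)C(=O)O)[C@H]1CCC#C
F4 | step 4 | 15-hydroxylabda-8(17),13E-dien-18-oic acid | C=C1CC[C@@H]2[C@](C)(CCC[C@@]2(C)C(=O)O)[C@H]1CC/C(C)=C/CO
F5 | step 3 | bis[2-(trimethylsilyl)ethoxymethyl] 13,14,15,16-tetranorlabd-8(17)-ene-12,18-dioate | C=C1CC[C@@H]2[C@](C)(CCC[C@@]2(C)C(=O)OCOCC[Si](C)(C)C)[C@H]1CC(=O)OCOCC[Si](C)(C)C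
F6 | step 3 | 18-[2-(trimethylsilyl)ethoxymethyl] hydrogen 13,14,15,16-tetranorlabd-8(17)-ene-12,18-dioate | C=C1CC[C@@H]2[C@](C)(CCC[C@@]2(C)C(=O)OCOCC[Si](C)(C)C)[C@H]1CC(=O)O
F7 | step 3 | 12-(1,3-dioxoisoindolin-2-yl) 18-[2-(trimethylsilyl)ethoxymethyl] 13,14,15,16-tetranorlabd-8(17)-ene-12,18-dioate | C=C1CC[C@@H]2[C@](C)(CCC[C@@]2(C)C(=O)OCOCC[Si](C)(C)C)[C@H]1CC(=O)ON1C(=O)c2ccccc2C1=O
F8 | step 3 | 2-(trimethylsilyl)ethoxymethyl 15-acetoxylabda-8(17),13E-dien-18-oate | C=C1CC[C@@H]2[C@](C)(CCC[C@@]2(C)C(=O)OCOCC[Si](C)(C)C)[C@H]1CC/C(C)=C/COC(C)=O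
F9 | step 2 | 8β-hydroxy-17-trimethylsilyl-13,14,15,16-tetranorlabdane-12,18-dioic acid | C[Si](C)(C)C[C@]1(O)CC[C@@H]2[C@](C)(CCC[C@@]2(C)C(=O)O)[C@H]1CC(=O)O
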